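Ring B is built last from a non-aromatic precursor. Its C1(OH)–C2(OAr) edge is the O–C–C–O unit of an aryloxyacetic acid, and its C3(H)–C4(Br)–C5(H)–C6(Br) arc is C6–C5–C4–C3 of 3,5-dibromo-2-pyrone. One inverse-demand Diels–Alder reaction joins the pyrone to the ketene bis(trimethylsilyl) acetal of (2,3,4-tribromo-6-methoxyphenoxy)acetic acid. Loss of CO2 and Me3SiOH in the same flask then delivers ring B with both bromines, the hydroxyl and the diaryl ether oxygen already in place. No aryl C–O coupling and no late bromination is needed. Ring A is tribrominated guaiacol, O-alkylated with a bromoacetate.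

Key step: step 5

Remark: transient compounds 10 and 11 are expected as racemates (10 also as an endo/exo mixture); all of their stereocentres vanish on aromatization, and the target is achiral.

Step 1
Reactants: 1 guaiacol (2-methoxyphenol)
Product: 2 2,3,4-tribromo-6-methoxyphenol (4,5,6-tribromoguaiacol)
Conditions: Br2 (3.05 equiv), AcOH, 15 °C → rt, dark; aq. NaHSO3 quench
Reagents that add atoms: bromine, BrBr
Why: Electrophilic aromatic bromination, in which bromine is expected to enter para to OH, then para to OMe and finally ortho to OH, leaving the least activated C–H (next to OMe, meta to OH) untouched at three equivalents; the position of the lone ring proton is to be verified by an NOE to OMe.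

Step 2
Reactants: 2 2,3,4-tribromo-6-methoxyphenol; 3 methyl bromoacetate
Product: 5 (2,3,4-tribromo-6-methoxyphenoxy)acetic acid, via methyl ester 4 (not isolated)
Conditions: K2CO3 (2 equiv), 3 (1.1 equiv), MeCN, 60 °C; then LiOH (3 equiv), H2O, rt; then 1 M HCl to pH 1, crystallize
Reagents that add atoms: LiOH (lithium hydroxide), [Li+].[OH-]
Why: Williamson ether synthesis (SN2 of the acidic, hindered phenoxide on the unhindered α-bromo ester) followed by ester saponification in the same flask, conditions to which the aryl bromides and the aryl methyl ether are inert.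

Step 3
Reactants: 5 (2,3,4-tribromo-6-methoxyphenoxy)acetic acid
Product: 7 1,1-bis(trimethylsilyloxy)-2-(2,3,4-tribromo-6-methoxyphenoxy)ethene, via trimethylsilyl ester 6 (not isolated)
Conditions: LiN(SiMe3)2 (1.05 equiv), THF, −78 °C; Me3SiCl (2.5 equiv), −78 → 0 °C; then −78 °C, LiN(SiMe3)2 (1.15 equiv), → rt; evaporate, dry PhMe, filter under Ar, use the solution directly
Reagents that add atoms: chlorotrimethylsilane, C[Si](C)(C)Cl
Why: Formation of a ketene bis(silyl) acetal by O-silylation of the lithium carboxylate and amide-base enolization of the silyl ester with in situ silyl chloride trapping on oxygen, using a hindered base that is too weak and too cold for bromine–lithium exchange or ring metalation; the two identical silyloxy groups exclude E/Z isomers.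

Step 4
Reactants: 8 coumalic acid (2-oxo-2H-pyran-5-carboxylic acid)
Product: 9 3,5-dibromo-2H-pyran-2-one
Conditions: NBS (2.3 equiv), LiOAc (1.2 equiv), MeCN–H2O, rt
Reagents that add atoms: N-bromosuccinimide, O=C1CCC(=O)N1Br
Why: Hunsdiecker-type bromodecarboxylation at C5 combined with electrophilic bromination at C3, the two nucleophilic carbons of the pyrone, a known one-flask conversion of this acid.

Step 5
Reactants: 7 1,1-bis(trimethylsilyloxy)-2-(2,3,4-tribromo-6-methoxyphenoxy)ethene; 9 3,5-dibromo-2H-pyran-2-one
Product: 13 2,4-dibromo-6-(2,3,4-tribromo-6-methoxyphenoxy)phenol, via bridged lactone 10 (not isolated), via cyclohexadiene acetal 11 (not isolated), via aryl silyl ether 12 (not isolated)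
Conditions: 7 (2.5 equiv), dry PhMe, Ar, rt → 110 °C; evaporate; then 0.1 M HCl in MeOH, rt
Reagents that add atoms: none
Why: Inverse-electron-demand Diels–Alder reaction: the electron-rich ketene acetal 7 adds across C3 and C6 of the electron-poor pyrone 9 (concerted but asynchronous, or conjugate addition at C6 followed by collapse of the zwitterion) to give bridged lactone 10, which on heating expels CO2 by retro-[4+2] to give diene 11. Diene 11 can aromatize only by 1,2-elimination of Me3SiOH, since its acetal carbon has no hydrogen with which the aryloxy group could depart, so the phenolic oxygen is kept as silyl ether 12 and freed by acidic methanolysis. The closest known reaction type is the cycloaddition of electron-poor 2-pyrones with ketene acetals and enol ethers, which gives aryl ethers after loss of CO2 and an alcohol. Ring B is closed by an intermolecular [4+2] annulation that forms both new C–C bonds (pyrone C6 to the CH(OAr) carbon, pyrone C3 to the acetal carbon), with C2 and O1 of the pyrone leaving as CO2. The stereocentres of 10 and 11 are transient and need no control. The only selectivity needed is regiochemical and is set by polarization: the largest HOMO coefficient of 7 lies on the aryloxy-bearing carbon (pushed by two silyloxy donors) and the largest LUMO coefficient of 9 on C6, which places O–Si next to C–Br and O–aryl next to C–H, as ring B requires.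

Compound list
1 | guaiacol (2-methoxyphenol) | COc1ccccc1O | starting material
2 | 2,3,4-tribromo-6-methoxyphenol (4,5,6-tribromoguaiacol; OH at C1, Br at C2, C3 and C4, H at C5, OMe at C6) | COc1cc(Br)c(Br)c(Br)c1O | intermediate
3 | methyl bromoacetate | COC(=O)CBr | starting material
4 | methyl (2,3,4-tribromo-6-methoxyphenoxy)acetate | COC(=O)COc1c(OC)cc(Br)c(Br)c1Br | intermediate
5 | (2,3,4-tribromo-6-methoxyphenoxy)acetic acid | OC(=O)COc1c(OC)cc(Br)c(Br)c1Br | intermediate
6 | trimethylsilyl (2,3,4-tribromo-6-methoxyphenoxy)acetate | C[Si](C)(C)OC(=O)COc1c(OC)cc(Br)c(Br)c1Br | intermediate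
7 | 1,1-bis(trimethylsilyloxy)-2-(2,3,4-tribromo-6-methoxyphenoxy)ethene (ketene bis(trimethylsilyl) acetal of 5) | C[Si](C)(C)OC(O[Si](C)(C)C)=COc1c(OC)cc(Br)c(Br)c1Br | intermediate
8 | coumalic acid (2-oxo-2H-pyran-5-carboxylic acid) | OC(=O)c1ccc(=O)oc1 | starting material
9 | 3,5-dibromo-2H-pyran-2-one | O=c1occ(Br)cc1Br | intermediate
10 | 4,6-dibromo-7-(2,3,4-tribromo-6-methoxyphenoxy)-8,8-bis(trimethylsilyloxy)-2-oxabicyclo[2.2.2]oct-5-en-3-one (racemic, endo/exo mixture at C7) | O=C1OC2C(Br)=CC1(Br)C(O[Si](C)(C)C)(O[Si](C)(C)C)C2Oc1c(OC)cc(Br)c(Br)c1Br | intermediate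
11 | 1,3-dibromo-5-(2,3,4-tribromo-6-methoxyphenoxy)-6,6-bis(trimethylsilyloxy)cyclohexa-1,3-diene (racemic) | C[Si](C)(C)OC1(O[Si](C)(C)C)C(Br)=CC(Br)=CC1Oc1c(OC)cc(Br)c(Br)c1Br | intermediate
12 | [2,4-dibromo-6-(2,3,4-tribromo-6-methoxyphenoxy)phenoxy]trimethylsilane | C[Si](C)(C)Oc1c(Br)cc(Br)cc1Oc1c(OC)cc(Br)c(Br)c1Br | intermediate
13 | 2,4-dibromo-6-(2,3,4-tribromo-6-methoxyphenoxy)phenol | COc1cc(Br)c(Br)c(Br)c1Oc1cc(Br)cc(Br)c1O | target

Total step count: 5.
Longest linear sequence: 4 steps (steps 1, 2, 3 and 5, from guaiacol 1 to 13); step 4 is a one-step branch.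

Steps most likely to fail

Risk 1, step 5. The cycloaddition may be outrun by decay of the dienophile:
- the doubly ortho-substituted aryloxy group makes the trisubstituted alkene bulky;
- the silanol released on aromatization protonates unreacted 7;
- the bridged lactone may resist CO2 loss at 110 °C;
- a minor share of reversed orientation cannot be excluded.

This exact pairing of a halopyrone with an α-aryloxy ketene bis(silyl) acetal is without direct precedent. It would first be probed on a small scale, up to 140 °C in xylene, with the surplus of 7 recovered as acid 5 on work-up.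

Fallback, from 2 back to 13: the ring synthesis is given up and the diaryl ether is made by nucleophilic aromatic substitution. Phenol 2 and purchased 2,4-dibromo-6-fluorobenzaldehyde (O=Cc1c(F)cc(Br)cc1Br) with K2CO3 in DMAc at 100 °C should give 2,4-dibromo-6-(2,3,4-tribromo-6-methoxyphenoxy)benzaldehyde F1, because fluoride ortho to the formyl group is displaced far faster than either bromide. Baeyer–Villiger oxidation with mCPBA in CH2Cl2 should then give 2,4-dibromo-6-(2,3,4-tribromo-6-methoxyphenoxy)phenyl formate F2. Methanolysis (K2CO3, MeOH, rt) releases 13.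

Risk 2, step 3. Enolization may be incomplete or partly diverted to C-silylation, and the bis(trimethylsilyl) acetal may hydrolyse back to 6 or 5 during the solvent switch, so that step 5 receives a reagent of unknown titre. An aliquot would be assayed in C6D6 before use.

Fallback, from 5 back to 13: a robust, isolable silyl series replaces the in situ reagent.
- TBSCl and imidazole in DMF should give tert-butyldimethylsilyl (2,3,4-tribromo-6-methoxyphenoxy)acetate F3.
- LiN(SiMe3)2 and TBSCl in THF–DMPU at −78 °C → rt should give 1,1-bis(tert-butyldimethylsilyloxy)-2-(2,3,4-tribromo-6-methoxyphenoxy)ethene F4, which should tolerate a quick cold NaHCO3 wash and can be characterized and weighed.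
- Heating F4 with 9 in xylene (110–140 °C) should pass through 4,6-dibromo-8,8-bis(tert-butyldimethylsilyloxy)-7-(2,3,4-tribromo-6-methoxyphenoxy)-2-oxabicyclo[2.2.2]oct-5-en-3-one F5 and 1,3-dibromo-6,6-bis(tert-butyldimethylsilyloxy)-5-(2,3,4-tribromo-6-methoxyphenoxy)cyclohexa-1,3-diene F6 to tert-butyl[2,4-dibromo-6-(2,3,4-tribromo-6-methoxyphenoxy)phenoxy]dimethylsilane F7.
- Bu4NF with AcOH in THF at 0 °C then gives 13.

Risk 3, step 1. Positional control may be lost in the later brominations: attack at the carbon next to OMe, over-bromination to the tetrabromide, or oxidation of the electron-rich phenol would give mixtures that are hard to separate.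

Fallback, from 1 back to 2: the halogens are introduced in two controlled stages. Br2 (2.0 equiv) in CH2Cl2 at 0 °C should give 4,5-dibromo-2-methoxyphenol F8, which is crystallized and checked for two para-disposed ring protons. An amine-directed ortho-bromination of the phenol (NBS, catalytic iPr2NH, CH2Cl2, 0 °C) then places the third bromine next to the hydroxyl and gives 2.

Further compounds
F1 | step 5 | 2,4-dibromo-6-(2,3,4-tribromo-6-methoxyphenoxy)benzaldehyde | O=Cc1c(Br)cc(Br)cc1Oc1c(OC)cc(Br)c(Br)c1Br
F2 | step 5 | 2,4-dibromo-6-(2,3,4-tribromo-6-methoxyphenoxy)phenyl formate | O=COc1c(Br)cc(Br)cc1Oc1c(OC)cc(Br)c(Br)c1Br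
F3 | step 3 | tert-butyldimethylsilyl (2,3,4-tribromo-6-methoxyphenoxy)acetate | CC(C)(C)[Si](C)(C)OC(=O)COc1c(OC)cc(Br)c(Br)c1Br
F4 | step 3 | 1,1-bis(tert-butyldimethylsilyloxy)-2-(2,3,4-tribromo-6-methoxyphenoxy)ethene | CC(C)(C)[Si](C)(C)OC(O[Si](C)(C)C(C)(C)C)=COc1c(OC)cc(Br)c(Br)c1Br
F5 | step 3 | 4,6-dibromo-8,8-bis(tert-butyldimethylsilyloxy)-7-(2,3,4-tribromo-6-methoxyphenoxy)-2-oxabicyclo[2.2.2]oct-5-en-3-one (racemic, endo/exo mixture) | O=C1OC2C(Br)=CC1(Br)C(O[Si](C)(C)C(C)(C)C)(O[Si](C)(C)C(C)(C)C)C2Oc1c(OC)cc(Br)c(Br)c1Br
F6 | step 3 | 1,3-dibromo-6,6-bis(tert-butyldimethylsilyloxy)-5-(2,3,4-tribromo-6-methoxyphenoxy)cyclohexa-1,3-diene (racemic) | CC(C)(C)[Si](C)(C)OC1(O[Si](C)(C)C(C)(C)C)C(Br)=CC(Br)=CC1Oc1c(OC)cc(Br)c(Br)c1Br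
F7 | step 3 | tert-butyl[2,4-dibromo-6-(2,3,4-tribromo-6-methoxyphenoxy)phenoxy]dimethylsilane | CC(C)(C)[Si](C)(C)Oc1c(Br)cc(Br)cc1Oc1c(OC)cc(Br)c(Br)c1Br
F8 | step 1 | 4,5-dibromo-2-methoxyphenol | COc1cc(Br)c(Br)cc1O
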